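**Late readings.** At 20.0 min, the last reading of the ochre run, in which the enzyme turns starting material into target beside a protic impurity, target reads 67.6 % and starting material 0 %; at 4.00 min they already read 67.7 % and 0.2 %. The blue run also shows starting material at 0 % by 4.00 min. The asked 25 min is 6.25 times that first reading, so the end of each flask is read as a split of the starting material, with no clock in it.

the same everywhere: starting material 0.17 M; enzyme 17 µM

|  | protic impurity | remark | time |
|---|---|---|---|
| blue | 0.064 M | run made earlier |  |
| ochre | 1.3 M | run made earlier |  |
| south-west | 0.0800 M |  | 25 min |
| south-east | 0.150 M |  | 25 min |
| south | 0.300 M |  | 25 min |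
| east | 0.600 M |  | 25 min |
| north | 1.50 M |  | 25 min |

- blue (time / min: target / %, starting material / %): 4.00: 97.7, 0; 8.00: 96.5, 0.7; 12.0: 97.4, 0; 20.0: 97.2, 0.7
- ochre (time / min: target / %, starting material / %): 4.00: 67.7, 0.2; 8.00: 67.8, 0; 12.0: 68.1, 0; 20.0: 67.6, 0

(each reading ± 0.5 percentage points)

- "hardly changes" means that all values lie within two and a half points (for a concentration: within two and a half percent of the largest)

* amount of target at the end, in percent of the starting material charged for south-west, south-east, south, east, north, in this order
* the course of these numbers from the first flask to the last (falls all the way / hardly changes / falls, then rises / rises, then falls / rises all the way)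

**Two extremes.** An impurity that takes nothing leaves target at 100 %. One that titrates starting material mole for mole leaves 62.4 % in the blue run and no target in the ochre run, whose impurity charge is larger than the charge of starting material. The blue run reads 97.2 % and the ochre run 67.6 %, both between these limits, so impurity and enzyme compete for the starting material.

**Selectivity factor.** Let c be the impurity charge and S the missing part over the target part, divided by c: a selectivity factor per unit of impurity concentration. The ochre run gives S = 0.369 L mol⁻¹. The blue run reads 0.450 L mol⁻¹, but from a missing part of 2.8 percentage points with scatter 0.5 points. Across a factor of 20.3 in c, S therefore holds within that scatter. The missing part of the ochre run equals 4.24 % of its impurity charge, so in that run the impurity stays near its charge, a pseudo-first-order partner. The target fraction is then 1/(1 + S·c), which gives 97.1 % for south-west and 64.4 % for north.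

**The forecast.** It holds that “The yield is therefore set by a partition”, and it gives 96.7 %, 94.2 %, 89.4 %, 81.4 % and 64.8 %, a course that falls all the way. It fits both runs with order 0.95, whereas the reckoning above takes first order from the ochre run, so the two part slightly at south-west.

**The flasks.** They end at 97.0 %, 94.5 %, 89.7 %, 81.5 % and 64.6 % target, a course that falls all the way.

    starting material + protic impurity → quenched substrate (k = 1.26 L mol⁻¹ min⁻¹)
    starting material + enzyme → target + enzyme, rate k2*[starting material]*[enzyme]/(1 + ([starting material]/Km2) + ([target]/Kp2)) (0.0724 M, 0.218 M, k = 4.71 × 10⁵ L mol⁻¹ min⁻¹)

**Rate ratio.** At 0.245 min in south-west, the enzyme step uses starting material 32 times as fast as the step with protic impurity into quenched substrate, and over the whole run 1/(S·c) from the ochre reading puts target over loss at 33.9 for that flask, which at 25.0 min holds 3.01 % quenched substrate. For north the same S gives a ratio of 1.81 and a target of 64.4 %, and that flask ends at 64.6 % target with 35.4 % quenched substrate.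

The readings were computed for substances that don't exist.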